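**Retrosynthetic overview**

1. Numbering: bicyclo[3.2.1]oct-3-ene-2,8-dione core C1–C8 (bridgeheads C1 and C5, ketones C2 and C8, alkene C3=C4, aryl-bearing C6 on C5 and C7 on C1), fused cyclopentane C4–C5–C9–C10–C11, indane methine C12. The strategy rests on C1, which lies between the C2 and C8 carbonyls of the six-membered ring and is 1,5 to the benzylic C7–H2 of the diarylethyl arm on quaternary C5.
2. Last C–C bond: C1–C7, by C–H insertion of a rhodium carbenoid from the ring-fused (C4–C5 shared, not spiro) 2-diazocyclohex-4-ene-1,3-dione. This closes the cyclopentanone C1–C7–C6–C5–C8 and gives the bicyclo[3.2.1]octene as its heptamethyl ether; BBr3 then frees the seven phenols.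
3. The diazo dione comes from the cyclic 1,3-dione, whose six-membered ring is closed by aldol condensation (C3 onto C4) of a C5-bound 3-oxobutanoyl group. The C5–C6 bond and both stereocentres come from a catalytic Michael addition of a 2-acetyl ketone to 4-methoxy-β-nitrostyrene; the nitro group is then exchanged for the 3,5-dimethoxyphenyl group.
4. The indane-fused cyclopentanone comes from (R)-4-silyloxycyclopentenone: conjugate addition of the 3,5-dimethoxyphenyl group, aldol with 4-methoxybenzaldehyde, Friedel–Crafts closure of the indane, elimination to the C5=C9 enone, conjugate addition of the C9 aryl group.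
5. Order of ring formation: cyclopentane C4–C5–C9–C10–C11 (purchased), indane five-membered ring, six-membered dione ring, bridging cyclopentanone (key step).

Key step: step 12

Remark: the (1R,2R) thiourea of step 6 is assumed to attack the nitroalkene with the facial sense it shows with malonates (which corresponds to 6S here); if the sense proves opposite, the (1S,2S) antipode is used.

**Route**

Step 1
Reactants: 1 (R)-4-[(tert-butyldimethylsilyl)oxy]cyclopent-2-en-1-one; 2 (3,5-dimethoxyphenyl)magnesium chloride; 3 4-methoxybenzaldehyde
Product: 5 silyloxy aldol adduct (2,3-trans-3,4-trans cyclopentanone; carbinol epimers), via chloromagnesium enolate 4 (not isolated)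
Conditions: 2 (1.3 equiv), CuBr·SMe2 (10 mol %), THF, −78 °C; then 3 (1.5 equiv), −78 → −40 °C; aq. NH4Cl
Reagents that add atoms: none
Why: Copper-catalysed conjugate addition of the aryl Grignard reagent takes place anti to the C9 silyloxy group and sets C10, and the regiodefined enolate 4 is trapped at C11 by the aldehyde (aldol addition, three-component coupling), the configurations at C11 and at the carbinol carbon C12 being of no consequence because both are reset in step 2.

Step 2
Reactants: 5 silyloxy aldol adduct
Product: 6 tricyclic silyloxy ketone (cis-fused indane–cyclopentanone)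
Conditions: BF3·OEt2 (2 equiv), CH2Cl2, −78 → 0 °C
Reagents that add atoms: none
Why: Intramolecular Friedel–Crafts alkylation: BF3 ionises the p-methoxybenzylic carbinol, C11 equilibrates through the enol to the cis arrangement that alone allows ring closure, and the ortho carbon of the 3,5-dimethoxyphenyl ring captures the C12 cation to give the cis-fused indane with the C12 aryl group on the convex face (trans to C4), the outcome of a reversible, thermodynamically controlled closure.

Step 3
Reactants: 6 tricyclic silyloxy ketone
Product: 7 tricyclic enone (C4 ketone, C5=C9)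
Conditions: TsOH·H2O (0.2 equiv), toluene, 60 °C
Reagents that add atoms: none
Why: Acid-catalysed β-elimination (desilylation, then dehydration of the β-hydroxy ketone) gives the C5=C9 enone under conditions that avoid base, which would move the double bond into conjugation with the benzo ring, while C10 stays fixed by the cis ring fusion.

Step 4
Reactants: 7 tricyclic enone; 8 (4-methoxyphenyl)magnesium bromide
Product: 9 tricyclic ketone carrying the C9 4-methoxyphenyl group
Conditions: 8 (1.5 equiv), CuBr·SMe2 (20 mol %), THF, −78 → −40 °C; aq. NH4Cl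
Reagents that add atoms: none
Why: Copper-catalysed conjugate addition of the aryl Grignard reagent to the bicyclo[3.3.0]octenone occurs on the convex face, anti to the benzo ring on C10, which sets C9 with its aryl group trans to that ring.

Step 5
Reactants: 9 tricyclic ketone
Product: 10 2-acetyl ketone (acetyl on C5; largely enolised)
Conditions: MgBr2·OEt2 (2.5 equiv), i-Pr2NEt (3 equiv), 1-acetylbenzotriazole (1.3 equiv), CH2Cl2, rt
Reagents that add atoms: 1-acetyl-1H-benzotriazole, CC(=O)n1nnc2ccccc12
Why: Crossed Claisen acylation under soft enolisation takes place at C5, the only methylene α-carbon, because acylation at the tertiary ring-fusion carbon C11 would give a crowded diketone that cannot be held as a magnesium enolate.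

Step 6
Reactants: 10 2-acetyl ketone; 11 (E)-1-methoxy-4-(2-nitroethenyl)benzene
Product: 12 Michael adduct (quaternary C5; C6 S; CH2NO2 as C7)
Conditions: 1-[3,5-bis(trifluoromethyl)phenyl]-3-[(1R,2R)-2-(dimethylamino)cyclohexyl]thiourea (10 mol %), toluene, rt
Reagents that add atoms: none
Why: Thiourea-catalysed Michael addition: the bifunctional catalyst binds the nitro group and the dicarbonyl enol, the enol carbon C5 adds on its face anti to the adjacent C9 aryl group (quaternary C5, arm trans to that aryl group) and the catalyst selects the face of the nitroalkene (C6, S), the substrate bias and this catalyst antipode being matched.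

Step 7
Reactants: 12 Michael adduct; 13 1-bromo-3,5-dimethoxybenzene
Product: 14 arylated nitro compound (C7 epimers)
Conditions: Pd2(dba)3 (2.5 mol %), 2-(di-tert-butylphosphino)-2′-methylbiphenyl (10 mol %), Cs2CO3 (1.2 equiv), 1,2-dimethoxyethane, 50 °C; aq. NH4Cl
Reagents that add atoms: none
Why: Palladium-catalysed α-arylation of the primary nitroalkane through its caesium nitronate installs the 3,5-dimethoxyphenyl group on C7, the more acidic product staying as its nitronate so that a second arylation is avoided, and the C7 epimers are carried on because C7 becomes a methylene group in step 8.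

Step 8
Reactants: 14 arylated nitro compound
Product: 15 diketone with the complete C6–C7 arm
Conditions: Bu3SnH (3 equiv), AIBN (0.2 equiv), toluene, 110 °C
Reagents that add atoms: none
Why: Radical denitration with tin hydride removes the secondary benzylic nitro group (the stannyl radical adds to the nitro oxygen and the benzylic C7 radical takes hydrogen from Bu3SnH), and ketones and aryl ethers are untouched.

Step 9
Reactants: 15 diketone with the complete arm
Product: 16 triketone (3-oxobutanoyl group C8–C1–C2–C3 on C5)
Conditions: MgBr2·OEt2 (2.5 equiv), i-Pr2NEt (3 equiv), 1-acetylbenzotriazole (1.3 equiv), CH2Cl2, rt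
Reagents that add atoms: 1-acetyl-1H-benzotriazole, CC(=O)n1nnc2ccccc12
Why: Crossed Claisen acylation under soft enolisation: the magnesium-chelated diketone can enolise only at the acetyl methyl group (C1), C5 being quaternary, and the non-nucleophilic amine base avoids retro-Claisen cleavage of the 2,2-disubstituted 1,3-diketone.

Step 10
Reactants: 16 triketone
Product: 18 ring-fused cyclohex-4-ene-1,3-dione, via bicyclic ketol 17 (not isolated)
Conditions: LiN(i-Pr)2 (2.5 equiv), THF, −78 → 0 °C; then 2 M HCl, THF, rt
Reagents that add atoms: none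
Why: Intramolecular aldol condensation: the terminal carbanion (C3) of the 1,3-diketone dianion adds to the C4 ketone in a 6-(enolexo)-exo-trig closure to ketol 17, and acid then dehydrates it to the conjugated C3=C4 dione, the ring closure of the second stage of a Robinson annulation.

Step 11
Reactants: 18 ring-fused cyclohex-4-ene-1,3-dione
Product: 19 ring-fused 2-diazocyclohex-4-ene-1,3-dione (diazo group on C1)
Conditions: 4-acetamidobenzenesulfonyl azide (1.2 equiv), Et3N (2 equiv), MeCN, 0 °C → rt
Reagents that add atoms: 4-acetamidobenzenesulfonyl azide, CC(=O)Nc1ccc(cc1)S(=O)(=O)N=[N+]=[N-]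
Why: Regitz diazo transfer from the sulfonyl azide to C1, the only carbon flanked by two carbonyl groups, of the triethylammonium enolate of the cyclic 1,3-dione.

Step 12
Reactants: 19 ring-fused 2-diazocyclohex-4-ene-1,3-dione
Product: 20 heptamethyl ether of the target
Conditions: Rh2(cap)4 (cap = caprolactamate, 2 mol %), ClCH2CH2Cl, 80 °C, slow addition of 19 over 4 h
Reagents that add atoms: none
Why: Proposed new method: Rh2(cap)4 takes N2 from 19 to give an electrophilic carbenoid at C1 that is held in the plane of the six-membered ring between the C2 and C8 carbonyls, and its vacant orbital, perpendicular to that plane, meets a benzylic C7–H bond of the arm that stands pseudo-axial on C5, so that a concerted three-centre insertion with retention at C7 forms C1–C7. The closest known reaction type is the dirhodium-catalysed 1,5 C–H insertion of α-diazo-β-dicarbonyl compounds to cyclopentanones, which here is asked to work with the carbenoid carbon inside the ring so that the new bond bridges ring positions C1 and C5, a mode that has not been shown for cyclic 2-diazo-1,3-diones. The ring closed is the cyclopentanone C1–C7–C6–C5–C8, through a five-membered (1,5) insertion transition state, which turns the cyclohexenedione into the bicyclo[3.2.1]oct-3-ene-2,8-dione. C1 is fixed by the bridge (the new bond must lie on the face of the ring that carries the arm), and C7 by the choice between its two hydrogens: the transition state that keeps the 3,5-dimethoxyphenyl group trans to the C6 aryl group, and therefore endo towards the C2–C3=C4 bridge, avoids eclipsing the two aryl groups on the forming ring. The step needs insertion to win over attack on the electron-rich arenes, Wolff ring contraction and carbenoid dimerisation; the electron-rich carboxamidate ligands temper the carbenoid in favour of C–H insertion, slow addition keeps the diazo compound dilute, and the other C–H bonds that are 1,5 to C1 (C10–H and C11–H) cannot react because bonding them to C1 would leave the C3=C4 double bond at a bridgehead.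

Step 13
Reactants: 20 heptamethyl ether of the target
Product: 21 target CNP0407321.1
Conditions: BBr3 (14 equiv), CH2Cl2, −78 °C → rt; ice-water quench
Reagents that add atoms: none
Why: Cleavage of the seven aryl methyl ethers with BBr3 (Lewis acid-mediated O-demethylation) leaves the skeleton intact, since C1 is a bridgehead that cannot enolise and the quench is kept aqueous and non-basic to avoid retro-Claisen opening of the 1,3-diketone.

**Compound list**

1 | (R)-4-[(tert-butyldimethylsilyl)oxy]cyclopent-2-en-1-one | O=C1C=C[C@H](O[Si](C)(C)C(C)(C)C)C1 | starting material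
2 | (3,5-dimethoxyphenyl)magnesium chloride (THF solution) | COc1cc([Mg]Cl)cc(OC)c1 | starting material
3 | 4-methoxybenzaldehyde | COc1ccc(C=O)cc1 | starting material
4 | chloromagnesium enolate of the conjugate adduct (enolate C4=C11; C10 aryl trans to the C9 silyloxy group) | Cl[Mg]OC1=C[C@@H](c2cc(OC)cc(OC)c2)[C@H](O[Si](C)(C)C(C)(C)C)C1 | intermediate
5 | 4-[(tert-butyldimethylsilyl)oxy]-3-(3,5-dimethoxyphenyl)-2-[hydroxy(4-methoxyphenyl)methyl]cyclopentan-1-one, 2,3-trans, 3,4-trans, carbinol epimers | O=C1C[C@@H](O[Si](C)(C)C(C)(C)C)[C@H](c2cc(OC)cc(OC)c2)[C@H]1C(O)c1ccc(OC)cc1 | intermediate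
6 | tricyclic silyloxy ketone: cis-fused 5,7-dimethoxyindane–cyclopentanone, C4 ketone, C9 silyloxy trans to the benzo ring on C10, C12 4-methoxyphenyl trans to C4 | O=C1[C@H]2[C@H](c3ccc(OC)cc3)c3c(OC)cc(OC)cc3[C@H]2[C@H](O[Si](C)(C)C(C)(C)C)C1 | intermediate
7 | tricyclic enone: C4 ketone, C5=C9, C10, C11 and C12 as in 6 | O=C1[C@H]2[C@H](c3ccc(OC)cc3)c3c(OC)cc(OC)cc3[C@H]2C=C1 | intermediate
8 | (4-methoxyphenyl)magnesium bromide (THF solution) | COc1ccc([Mg]Br)cc1 | starting material
9 | tricyclic ketone with the C9 4-methoxyphenyl group trans to the benzo ring on C10 | O=C1[C@H]2[C@H](c3ccc(OC)cc3)c3c(OC)cc(OC)cc3[C@H]2[C@H](c2ccc(OC)cc2)C1 | intermediate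
10 | 2-acetyl ketone: 9 with an acetyl group (C8, C1) on C5; C5 epimerisable, largely enolised, drawn as the diketone | O=C1[C@H]2[C@H](c3ccc(OC)cc3)c3c(OC)cc(OC)cc3[C@H]2[C@H](c2ccc(OC)cc2)C1C(C)=O | intermediate
11 | (E)-1-methoxy-4-(2-nitroethenyl)benzene | COc1ccc(/C=C/[N+](=O)[O-])cc1 | starting material
12 | Michael adduct: quaternary C5 carrying the acetyl group (cis to the C9 aryl group) and the (S)-1-(4-methoxyphenyl)-2-nitroethyl arm | O=C1[C@H]2[C@H](c3ccc(OC)cc3)c3c(OC)cc(OC)cc3[C@H]2[C@H](c2ccc(OC)cc2)[C@@]1(C(C)=O)[C@H](c1ccc(OC)cc1)C[N+](=O)[O-] | intermediate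
13 | 1-bromo-3,5-dimethoxybenzene | COc1cc(Br)cc(OC)c1 | starting material
14 | arylated nitro compound: 12 with a 3,5-dimethoxyphenyl group on the nitro-bearing C7 (C7 epimers) | O=C1[C@H]2[C@H](c3ccc(OC)cc3)c3c(OC)cc(OC)cc3[C@H]2[C@H](c2ccc(OC)cc2)[C@@]1(C(C)=O)[C@H](c1ccc(OC)cc1)C(c1cc(OC)cc(OC)c1)[N+](=O)[O-] | intermediate
15 | diketone with the complete arm CH(4-methoxyphenyl)–CH2(3,5-dimethoxyphenyl) on C5 | O=C1[C@H]2[C@H](c3ccc(OC)cc3)c3c(OC)cc(OC)cc3[C@H]2[C@H](c2ccc(OC)cc2)[C@@]1(C(C)=O)[C@H](c1ccc(OC)cc1)Cc1cc(OC)cc(OC)c1 | intermediate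
16 | triketone: acetyl group of 15 extended to 3-oxobutanoyl (C8–C1–C2–C3); drawn as the keto tautomer | O=C1[C@H]2[C@H](c3ccc(OC)cc3)c3c(OC)cc(OC)cc3[C@H]2[C@H](c2ccc(OC)cc2)[C@@]1(C(=O)CC(C)=O)[C@H](c1ccc(OC)cc1)Cc1cc(OC)cc(OC)c1 | intermediate
17 | bicyclic ketol: C3 bonded to C4, tertiary alcohol at C4 (either epimer) | O=C1CC2(O)[C@H]3[C@H](c4ccc(OC)cc4)c4c(OC)cc(OC)cc4[C@H]3[C@H](c3ccc(OC)cc3)[C@]2([C@H](c3ccc(OC)cc3)Cc3cc(OC)cc(OC)c3)C(=O)C1 | intermediate
18 | ring-fused cyclohex-4-ene-1,3-dione (C2 and C8 ketones, C3=C4, C1H2, quaternary C5); enolised, drawn as the dione | O=C1C=C2[C@H]3[C@H](c4ccc(OC)cc4)c4c(OC)cc(OC)cc4[C@H]3[C@H](c3ccc(OC)cc3)[C@]2([C@H](c3ccc(OC)cc3)Cc3cc(OC)cc(OC)c3)C(=O)C1 | intermediate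
19 | ring-fused 2-diazocyclohex-4-ene-1,3-dione (diazo group on C1) | O=C1C=C2[C@H]3[C@H](c4ccc(OC)cc4)c4c(OC)cc(OC)cc4[C@H]3[C@H](c3ccc(OC)cc3)[C@]2([C@H](c3ccc(OC)cc3)Cc3cc(OC)cc(OC)c3)C(=O)C1=[N+]=[N-] | intermediate
20 | heptamethyl ether of the target | O=C1C=C2[C@H]3[C@H](c4ccc(OC)cc4)c4c(OC)cc(OC)cc4[C@H]3[C@H](c3ccc(OC)cc3)[C@]23C(=O)[C@H]1[C@H](c1cc(OC)cc(OC)c1)[C@H]3c1ccc(OC)cc1 | intermediate
21 | CNP0407321.1 | O=C1C=C2[C@H]3[C@H](c4ccc(O)cc4)c4c(O)cc(O)cc4[C@H]3[C@H](c3ccc(O)cc3)[C@]23C(=O)[C@H]1[C@H](c1cc(O)cc(O)c1)[C@H]3c1ccc(O)cc1 | target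

**Step count and risks**

Total steps: 13. Longest linear sequence: 13 steps (1 to 21); all other building blocks are commercial.

Most likely to fail:

1. Step 12 (proposed new method). The carbenoid may be diverted into addition to the 4-methoxyphenyl ring on C6, whose ipso and ortho carbons are as close to C1 as C7 is. It may also undergo Wolff ring contraction at the temperature the carboxamidate catalyst needs, or insert with poor discrimination between the two C7 hydrogens. Fallback, from 16 back to 20, moves the insertion to the open-chain stage, where it is the established cyclopentanone synthesis, and closes the six-membered ring last. Regitz diazo transfer to 16 (4-acetamidobenzenesulfonyl azide, Et3N, MeCN) should give the acyclic 2-diazo-1,3-diketone F1. Rh2(OAc)4 (1 mol %, CH2Cl2, reflux) should then insert C1 into the benzylic C7–H bond and give the spiro-fused 2-acetylcyclopentanone F2, with the 3,5-dimethoxyphenyl group trans to the C6 aryl group and C1 free to epimerise. Acid-catalysed aldol condensation of the acetyl methyl group (C3) onto the C4 ketone (TsOH·H2O, toluene, 80 °C) then closes the six-membered ring from the C1 epimer that can reach C4 and returns to 20.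

2. Step 7. The nitronate may fragment by retro-Michael reaction under the basic conditions, which would break the C5–C6 bond and lose the C6 configuration before arylation occurs. Fallback, from 12 back to 15, exchanges the nitro group by way of the aldehyde. A Nef reaction at low temperature (NaOMe, MeOH–CH2Cl2, −78 °C; O3; Me2S) should give the aldehyde F3. Addition of Grignard reagent 2 (THF, −78 °C) to the aldehyde, the most electrophilic carbonyl group, should give the benzylic carbinol F4 as an epimer mixture. Hydrogenolysis of the benzylic C–O bond (H2, Pd(OH)2/C, AcOH) returns to 15.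

3. Step 6. The crowded enol may add too slowly or reversibly to the nitroalkene, and facial selectivity at C5 may erode because the arm has to enter on the concave face. Fallback, from 10 directly to 15, is a cationic alkylation with commercial (E)-3,4′,5-trimethoxystilbene (TfOH 10 mol %, ClCH2CH2Cl, 50 °C). Protonation of the stilbene gives the p-methoxybenzylic cation at C6, which alkylates C5 of the enol, so that steps 7 and 8 fall away. C6 is then under substrate control only and the C6 epimer would have to be separated. No compound outside the compound list is made (F0).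

**Further compounds**

F1 | step 12 | acyclic 2-diazo-1,3-diketone (diazo group on C1 of the 3-oxobutanoyl chain of 16) | O=C1[C@H]2[C@H](c3ccc(OC)cc3)c3c(OC)cc(OC)cc3[C@H]2[C@H](c2ccc(OC)cc2)[C@@]1(C(=O)C(=[N+]=[N-])C(C)=O)[C@H](c1ccc(OC)cc1)Cc1cc(OC)cc(OC)c1
F2 | step 12 | spiro-fused 2-acetylcyclopentanone (C1–C7 bond formed, C1 epimerisable) | O=C1[C@H]2[C@H](c3ccc(OC)cc3)c3c(OC)cc(OC)cc3[C@H]2[C@H](c2ccc(OC)cc2)[C@]14C(=O)C(C(C)=O)[C@H](c1cc(OC)cc(OC)c1)[C@H]4c1ccc(OC)cc1
F3 | step 7 | aldehyde (C7 as CHO) | O=C1[C@H]2[C@H](c3ccc(OC)cc3)c3c(OC)cc(OC)cc3[C@H]2[C@H](c2ccc(OC)cc2)[C@@]1(C(C)=O)[C@H](c1ccc(OC)cc1)C=O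
F4 | step 7 | benzylic carbinol (C7 epimers) | O=C1[C@H]2[C@H](c3ccc(OC)cc3)c3c(OC)cc(OC)cc3[C@H]2[C@H](c2ccc(OC)cc2)[C@@]1(C(C)=O)[C@H](c1ccc(OC)cc1)C(O)c1cc(OC)cc(OC)c1
F0 | step 6 | none | none
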